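**Plan**
- Numbering (germacrane): C1–C10 form the ten-membered carbocycle, the oxolane oxygen bridges C3 and C10, the γ-lactone (C11, C12, C13 methylidene) sits on C6/C7, C14 is the CH2O carbon and C15 the methyl.
- Retrosynthesis: remove the C8 acyl group, the C11=C13 methylidene and the C14 silyl group; open the C3 hemiketal to a C3 ketone and a C10 hydroxyl. The C8 oxygen and the C10 oxygen are then 1,3-related through C9 inside the carbocycle and C10 is fully substituted, which is the imprint of an isoxazoline; C8–C9 and O–C10 are therefore cut together (C8 nitrile oxide plus C9=C10 methylidene), which opens the ten-membered ring.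
- The seco-oxime is cut at C6–C7 (anti-aldol of a succinyl imide) and C12–O (lactone); the enal is cut at C5–C6 (formylation), C4–C15 (carbomagnesiation), C3–C4 (acetylide addition) and C1–C2 (Johnson–Claisen).
- Forward: chain C14/C10/C9/C1–C6 (steps 1–7), aldol and γ-lactone (steps 9–10), carbocycle and isoxazoline together (step 14), oxolane by N–O cleavage and transannular hemiketalisation (step 15), then C8 reduction, methylenation, acylation, desilylation.
- Stereochemistry: C6/C7 from the (R)-4-benzyloxazolidinone anti-aldol; (Z)-C4=C5 from alkoxide-directed anti-carbomagnesiation; C10 from the cycloaddition under control of the cis-lactone; C3 follows C10 (only the cis-bridged hemiketal can close); C8 from an oxazaborolidine-controlled reduction; the side-chain centre from (R)-2-methylbutanoic acid.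

Key step: step 14

Remark: C3 is formed as both configurations in step 4, is carried as such through compounds 7–12 and 17–20, and becomes a carbonyl in step 12; it is therefore left undefined in those names and SMILES. All other stereocentres are single.

**Step 1**
Reactants: 1 2-methylidenepropane-1,3-diol
Product: 2 2-({[tert-butyl(dimethyl)silyl]oxy}methyl)prop-2-en-1-ol
Conditions: NaH (1.0 equiv), THF, 0 °C; TBSCl (1.0 equiv), 0 °C to rt
Reagents that add atoms: tert-butyldimethylsilyl chloride, CC(C)(C)[Si](C)(C)Cl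
Why: Williamson-type O-silylation of the monosodium alkoxide, whose poor solubility holds the symmetrical diol at the mono-ether stage.

**Step 2**
Reactants: 2 2-({[tert-butyl(dimethyl)silyl]oxy}methyl)prop-2-en-1-ol
Product: 5 ethyl 4-({[tert-butyl(dimethyl)silyl]oxy}methyl)pent-4-enoate, via mixed orthoester 3 (not isolated), via ketene acetal 4 (not isolated)
Conditions: MeC(OEt)3 (5 equiv), EtCO2H (cat.), 140 °C, EtOH distilled off
Reagents that add atoms: triethyl orthoacetate, CCOC(C)(OCC)OCC
Why: Johnson–Claisen rearrangement, in which acid-catalysed exchange gives mixed orthoester 3, loss of ethanol gives ketene acetal 4, and its chair [3,3] shift forms the C1–C2 bond and leaves the 1,1-disubstituted C9=C10 alkene beside the C14 silyl ether.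

**Step 3**
Reactants: 5 ethyl 4-({[tert-butyl(dimethyl)silyl]oxy}methyl)pent-4-enoate
Product: 6 4-({[tert-butyl(dimethyl)silyl]oxy}methyl)pent-4-enal
Conditions: i-Bu2AlH (1.05 equiv), CH2Cl2, −78 °C; Rochelle salt work-up
Reagents that add atoms: none
Why: Partial reduction of an ester with i-Bu2AlH, whose tetrahedral aluminium hemiacetal is stable at −78 °C and releases the aldehyde (C3) only on work-up.

**Step 4**
Reactants: 6 4-({[tert-butyl(dimethyl)silyl]oxy}methyl)pent-4-enal
Product: 7 6-({[tert-butyl(dimethyl)silyl]oxy}methyl)hept-6-en-1-yn-3-ol (racemic)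
Conditions: ethynylmagnesium bromide, THF, 0 °C
Reagents that add atoms: ethynylmagnesium bromide, C#C[Mg]Br
Why: Grignard 1,2-addition of the acetylide to the unhindered aldehyde brings in C4 and C5 together with the C3 carbinol that directs the next step, and the missing control at C3 is of no consequence.

**Step 5**
Reactants: 7 6-({[tert-butyl(dimethyl)silyl]oxy}methyl)hept-6-en-1-yn-3-ol
Product: 9 (1Z)-6-({[tert-butyl(dimethyl)silyl]oxy}methyl)-1-iodo-2-methylhepta-1,6-dien-3-ol, via magnesacycle 8 (not isolated)
Conditions: MeMgBr (3 equiv), CuI (10 mol %), THF, −10 °C to rt; then I2, −78 to 0 °C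
Reagents that add atoms: methylmagnesium bromide, C[Mg]Br; iodine, II
Why: Alkoxide-directed anti-carbomagnesiation of a propargylic alcohol under CuI catalysis delivers methyl (C15) to the internal carbon C4 and magnesium to the terminus within chelate 8, so that iodinolysis with retention places iodine cis to the carbinol carbon and fixes the (Z) geometry of C4=C5.

**Step 6**
Reactants: 9 (1Z)-6-({[tert-butyl(dimethyl)silyl]oxy}methyl)-1-iodo-2-methylhepta-1,6-dien-3-ol
Product: 10 triethylsilyl ether of 9, tert-butyl({(6Z)-7-iodo-6-methyl-2-methylidene-5-[(triethylsilyl)oxy]hept-6-en-1-yl}oxy)dimethylsilane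
Conditions: TESCl, imidazole, CH2Cl2, 0 °C
Reagents that add atoms: chlorotriethylsilane, CC[Si](CC)(CC)Cl
Why: Standard silylation of a secondary allylic alcohol, giving an ether that withstands organolithium and the aldol medium and is later removed by mild acid without loss of the tert-butyldimethylsilyl ether.

**Step 7**
Reactants: 10 triethylsilyl ether of 9
Product: 12 (2Z)-7-({[tert-butyl(dimethyl)silyl]oxy}methyl)-3-methyl-4-[(triethylsilyl)oxy]octa-2,7-dienal, via alkenyllithium 11 (not isolated)
Conditions: t-BuLi (2.1 equiv), Et2O, −78 °C; DMF, −78 to 0 °C; aq. NH4Cl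
Reagents that add atoms: N,N-dimethylformamide, CN(C)C=O
Why: Iodine–lithium exchange with retention of alkene geometry followed by formylation with DMF installs C6 as the aldehyde, and diethyl ether at −78 °C suppresses 1,4 oxygen-to-carbon silyl migration in alkenyllithium 11.

**Step 8**
Reactants: 13 monomethyl succinate (4-methoxy-4-oxobutanoic acid); 14 (R)-4-benzyloxazolidin-2-one
Product: 16 (4R)-4-benzyl-3-(4-methoxy-4-oxobutanoyl)oxazolidin-2-one, via mixed anhydride 15 (not isolated)
Conditions: t-BuCOCl, Et3N, THF, −20 °C; then 14, LiCl, rt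
Reagents that add atoms: none
Why: N-Acylation of the oxazolidinone through the mixed pivalic anhydride with LiCl/Et3N activation, a standard one-flask imide synthesis in which the nucleophile attacks the less hindered succinyl carbonyl.

**Step 9**
Reactants: 16 (4R)-4-benzyl-3-(4-methoxy-4-oxobutanoyl)oxazolidin-2-one; 12 (2Z)-enal
Product: 17 (4R)-4-benzyl-3-[(2S,3S,4Z)-9-({[tert-butyl(dimethyl)silyl]oxy}methyl)-2-(2-methoxy-2-oxoethyl)-5-methyl-6-[(triethylsilyl)oxy]-3-[(trimethylsilyl)oxy]deca-4,9-dienoyl]oxazolidin-2-one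
Conditions: MgCl2 (0.2 equiv), Et3N (2 equiv), TMSCl (1.5 equiv), EtOAc, rt
Reagents that add atoms: chlorotrimethylsilane, C[Si](C)(C)Cl
Why: MgCl2-catalysed direct anti-aldol reaction of an N-acyloxazolidinone, in which soft enolisation gives the chelated (Z)-magnesium enolate at the imide α-carbon, the enal (no enolisable α-hydrogen) adds to the face away from the benzyl group in a boat-type transition state and silylation of the aldolate turns the catalyst over, setting (7R) and (6S) in germacrane terms with the anti relationship that leads to the cis-lactone.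

**Step 10**
Reactants: 17 aldol adduct trimethylsilyl ether
Product: 19 (4R)-4-benzyl-3-({(2S,3S)-2-[(1Z)-6-({[tert-butyl(dimethyl)silyl]oxy}methyl)-3-hydroxy-2-methylhepta-1,6-dien-1-yl]-5-oxooxolan-3-yl}carbonyl)oxazolidin-2-one, via diol ester 18 (not isolated)
Conditions: PPTS (0.2 equiv), MeOH/CH2Cl2 (1:1), 0 °C to rt; evaporate, PhMe, 45 °C
Reagents that add atoms: none
Why: Mild acid methanolysis removes the trimethylsilyl and triethylsilyl ethers but not the tert-butyldimethylsilyl ether, and the freed C6 hydroxyl closes the γ-lactone on the methyl ester (5-exo-trig acyl substitution) while the imide keeps C8 at the acid oxidation level so that only the C6 oxygen can lactonise.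

**Step 11**
Reactants: 19 hydroxy lactone imide
Product: 20 (4R,5S)-5-[(1Z)-6-({[tert-butyl(dimethyl)silyl]oxy}methyl)-3-hydroxy-2-methylhepta-1,6-dien-1-yl]-4-(hydroxymethyl)oxolan-2-one
Conditions: NaBH4, THF/H2O (4:1), 0 °C; pH 7 buffer
Reagents that add atoms: none
Why: Reductive removal of the oxazolidinone with NaBH4 in wet THF, which reduces the activated exocyclic imide carbonyl far faster than the γ-lactone and returns the auxiliary, with a cold neutral work-up meant to prevent migration of the lactone to the new primary hydroxyl.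

**Step 12**
Reactants: 20 diol lactone
Product: 21 (2S,3S)-2-[(1Z)-6-({[tert-butyl(dimethyl)silyl]oxy}methyl)-2-methyl-3-oxohepta-1,6-dien-1-yl]-5-oxooxolane-3-carbaldehyde
Conditions: Dess–Martin periodinane (3 equiv), pyridine, CH2Cl2, 0 °C to rt; used crude
Reagents that add atoms: none
Why: Dess–Martin oxidation of both alcohols in one operation gives the C8 aldehyde and the C3 enone, erases the undefined C3 centre, and is mild enough under pyridine buffering to leave the epimerisable C7 centre and the (Z)-alkene untouched.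

**Step 13**
Reactants: 21 keto aldehyde
Product: 22 (4R,5S)-5-[(1Z)-6-({[tert-butyl(dimethyl)silyl]oxy}methyl)-2-methyl-3-oxohepta-1,6-dien-1-yl]-4-[(E)-(hydroxyimino)methyl]oxolan-2-one
Conditions: NH2OH·HCl (1.1 equiv), NaOAc, EtOH, 0 °C
Reagents that add atoms: hydroxylamine hydrochloride, NO.Cl
Why: Oxime condensation that is selective for the aldehyde over the hindered conjugated C3 ketone with one equivalent of hydroxylamine at 0 °C under acetate buffer.

**Step 14**
Reactants: 22 C8 aldoxime of the cis-lactone with the (Z)-enone chain and the C10 methylidene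
Product: 25 isoxazoline-bridged ten-membered (Z)-enone lactone (6S,7R,10R), via hydroximoyl chloride 23 (not isolated), via nitrile oxide 24 (not isolated)
Conditions: aq. NaOCl, CH2Cl2, 0 °C to rt; 22 added by syringe pump to about 2 mM
Reagents that add atoms: none
Why: NaOCl chlorinates the aldoxime to hydroximoyl chloride 23 and the basic aqueous phase removes HCl to give nitrile oxide 24, which adds to the C9=C10 methylidene in a concerted [3+2] step (intramolecular nitrile oxide–alkene cycloaddition; closest known type: bridged isoxazolines from ω-alkenyl nitrile oxides in medium and large rings). The carbocycle closes as a ten-membered ring in the endo (bridged) mode through the new C8–C9 bond, and the isoxazoline closes as the five-membered ring of the cycloaddition through the new O–C10 bond. Regiochemistry follows the 1,1-disubstituted alkene, dipole carbon to the CH2 terminus and oxygen to the substituted C10, the reverse sense requiring a nine-membered ring and a quaternary C–C bond. The new stereocentre C10 is set by the alkene face that the tether presents, which the cis-lactone (C6, C7) controls: C8 and the C5 arm leave the lactone on the same face and the (Z)-enone turns the chain back, and the fold that keeps CH2OTBS on the H6/H7 side and the N–O bridge on the lactone side is the less crowded one and leads to (10R), an assignment that has to be confirmed on 25, any 10-epimer being removed by chromatography. The step needs intramolecular reaction to outrun furoxan formation, which slow generation of 24 at high dilution and the preorganised cis-lactone/(Z)-alkene secure; the C4=C5 enone cannot compete because its adduct would be a bicyclo[2.2.1] bridgehead imine.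

**Step 15**
Reactants: 25 isoxazoline-bridged lactone
Product: 28 hemiketal ketone (3S,6S,7S,10R): 3-hydroxy-3,10-epoxy-8-oxo lactone with C14–OTBS, via hydroxy imine 26 (not isolated), via hydroxy diketone 27 (not isolated)
Conditions: Mo(CO)6 (1.2 equiv), MeCN/H2O (15:1), 80 °C; carried on at once
Reagents that add atoms: water, O
Why: Mo(CO)6 cleaves the N–O bond of the isoxazoline reductively, water hydrolyses hydroxy imine 26 to β-hydroxy ketone 27, and the tertiary C10 hydroxyl adds across the ring to the C3 ketone (transannular hemiketalisation) to close the oxolane, the C3 configuration following from C10 because only the cis-bridged hemiketal can span the ten-membered ring.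

**Step 16**
Reactants: 28 hemiketal ketone
Product: 29 (3S,6S,7R,8R,10R)-8-hydroxy hemiketal lactone
Conditions: (S)-1-methyl-3,3-diphenyltetrahydro-1H,3H-pyrrolo[1,2-c][1,3,2]oxazaborole (0.3 equiv), BH3·SMe2, THF, −30 °C; MeOH quench
Reagents that add atoms: none
Why: Corey–Bakshi–Shibata reduction, in which the (S)-oxazaborolidine binds the C8 carbonyl with the branched C7 side as the large group and delivers hydride to the face that gives the (8R) carbinol (the sense of acetophenone to (R)-1-phenylethanol), so that the catalyst and not the bicycle decides the face, while the C3 ketone stays masked as the hemiketal and the neutral work-up avoids lactone migration to O8.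

**Step 17**
Reactants: 29 8-hydroxy hemiketal lactone
Product: 30 3,8-bis(triethylsilyl) ether of 29
Conditions: TESOTf (2.5 equiv), 2,6-lutidine, CH2Cl2, −78 to 0 °C
Reagents that add atoms: triethylsilyl trifluoromethanesulfonate, CC[Si](CC)(CC)OS(=O)(=O)C(F)(F)F
Why: Silylation with TESOTf and 2,6-lutidine caps the secondary C8 hydroxyl and the tertiary hemiketal hydroxyl so that no acidic O–H and no latent C3 ketone are exposed to the amide base of the next step.

**Step 18**
Reactants: 30 bis(triethylsilyl) ether
Product: 34 α-methylidene lactone bis(triethylsilyl) ether, via lithium enolate 31 (not isolated), via Mannich base 32 (not isolated), via ammonium iodide 33 (not isolated)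
Conditions: LiN(i-Pr)2 (1.5 equiv), THF, −78 °C; CH2=NMe2+ I−, −78 °C to rt; MeI, rt; evaporate; aq. NaHCO3/EtOAc
Reagents that add atoms: dimethyl(methylidene)ammonium iodide, C=[N+](C)C.[I-]
Why: α-Methylenation of a γ-lactone by the Mannich route, in which the lithium enolate (the only acidic C–H is at C11, and C7 carries no leaving group) is aminomethylated by the iminium salt and quaternisation followed by base-induced elimination of trimethylamine gives the C11=C13 methylidene.

**Step 19**
Reactants: 34 α-methylidene lactone bis(triethylsilyl) ether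
Product: 35 α-methylidene lactone 3,8-diol with C14–OTBS
Conditions: AcOH/THF/H2O (3:1:1), rt
Reagents that add atoms: none
Why: Aqueous acetic acid hydrolyses the silyl ketal at C3 and the secondary triethylsilyl ether at C8 while the tert-butyldimethylsilyl ether on the neopentyl-type C14 oxygen survives, leaving C8–OH as the only acylable hydroxyl.

**Step 20**
Reactants: 35 α-methylidene lactone 3,8-diol; 36 (R)-2-methylbutanoic acid
Product: 38 8-O-[(2R)-2-methylbutanoyl] ester of 35, via O-acylisourea 37 (not isolated)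
Conditions: DCC, 4-(dimethylamino)pyridine (0.1 equiv), CH2Cl2, 0 °C to rt
Reagents that add atoms: none
Why: Steglich esterification, in which the secondary C8 hydroxyl is acylated by the carbodiimide-activated acid under 4-(dimethylamino)pyridine catalysis whereas the tertiary hemiketal hydroxyl is inert, and the mild conditions keep the (R) centre of the acid intact.

**Step 21**
Reactants: 38 C14 silyl ether of the target
Product: 39 CNP0328225.2, (3S,6S,7R,8R,10R,4Z)-3,14-dihydroxy-3,10-epoxy-8-[(2R)-2-methylbutanoyloxy]germacra-4,11(13)-dien-6,12-olide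
Conditions: HF·pyridine, THF, 0 °C to rt
Reagents that add atoms: none
Why: Fluoride-mediated cleavage of the silyl ether with HF·pyridine, which is acidic enough to spare the α-methylidene lactone, the ester and the hemiketal and to exclude acyl migration from O8 to O14.

**Compound list**
1 | 2-methylidenepropane-1,3-diol | C=C(CO)CO | starting material
2 | 2-({[tert-butyl(dimethyl)silyl]oxy}methyl)prop-2-en-1-ol | C=C(CO)CO[Si](C)(C)C(C)(C)C | intermediate
3 | mixed orthoester, tert-butyl({2-[(1,1-diethoxyethoxy)methyl]prop-2-en-1-yl}oxy)dimethylsilane | CCOC(C)(OCC)OCC(=C)CO[Si](C)(C)C(C)(C)C | intermediate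
4 | ketene acetal, tert-butyl[(2-{[(1-ethoxyethenyl)oxy]methyl}prop-2-en-1-yl)oxy]dimethylsilane | C=C(OCC)OCC(=C)CO[Si](C)(C)C(C)(C)C | intermediate
5 | ethyl 4-({[tert-butyl(dimethyl)silyl]oxy}methyl)pent-4-enoate | CCOC(=O)CCC(=C)CO[Si](C)(C)C(C)(C)C | intermediate
6 | 4-({[tert-butyl(dimethyl)silyl]oxy}methyl)pent-4-enal | O=CCCC(=C)CO[Si](C)(C)C(C)(C)C | intermediate
7 | 6-({[tert-butyl(dimethyl)silyl]oxy}methyl)hept-6-en-1-yn-3-ol (racemic) | C#CC(O)CCC(=C)CO[Si](C)(C)C(C)(C)C | intermediate
8 | chelated (Z)-alkenylmagnesium alkoxide (five-membered magnesacycle) | CC1=C[Mg]OC1CCC(=C)CO[Si](C)(C)C(C)(C)C | intermediate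
9 | (1Z)-6-({[tert-butyl(dimethyl)silyl]oxy}methyl)-1-iodo-2-methylhepta-1,6-dien-3-ol | I/C=C(/C)C(O)CCC(=C)CO[Si](C)(C)C(C)(C)C | intermediate
10 | triethylsilyl ether of 9 | I/C=C(/C)C(O[Si](CC)(CC)CC)CCC(=C)CO[Si](C)(C)C(C)(C)C | intermediate
11 | (Z)-alkenyllithium from 10 | [Li]/C=C(/C)C(O[Si](CC)(CC)CC)CCC(=C)CO[Si](C)(C)C(C)(C)C | intermediate
12 | (2Z)-7-({[tert-butyl(dimethyl)silyl]oxy}methyl)-3-methyl-4-[(triethylsilyl)oxy]octa-2,7-dienal | O=C/C=C(/C)C(O[Si](CC)(CC)CC)CCC(=C)CO[Si](C)(C)C(C)(C)C | intermediate
13 | monomethyl succinate | COC(=O)CCC(=O)O | starting material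
14 | (R)-4-benzyloxazolidin-2-one | O=C1N[C@H](Cc2ccccc2)CO1 | starting material
15 | mixed anhydride of 13 with pivalic acid | COC(=O)CCC(=O)OC(=O)C(C)(C)C | intermediate
16 | (4R)-4-benzyl-3-(4-methoxy-4-oxobutanoyl)oxazolidin-2-one | COC(=O)CCC(=O)N1[C@H](Cc2ccccc2)COC1=O | intermediate
17 | anti-aldol adduct, (2S,3S,4Z)-acyl chain, 3-OTMS, 6-OTES, on the (4R)-benzyloxazolidinone | COC(=O)C[C@H](C(=O)N1[C@H](Cc2ccccc2)COC1=O)[C@@H](O[Si](C)(C)C)/C=C(/C)C(O[Si](CC)(CC)CC)CCC(=C)CO[Si](C)(C)C(C)(C)C | intermediate
18 | desilylated 3,6-diol methyl ester of 17 | COC(=O)C[C@H](C(=O)N1[C@H](Cc2ccccc2)COC1=O)[C@@H](O)/C=C(/C)C(O)CCC(=C)CO[Si](C)(C)C(C)(C)C | intermediate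
19 | cis-lactone imide, (2S,3S)-oxolane, free C3 hydroxyl | O=C1C[C@H](C(=O)N2[C@H](Cc3ccccc3)COC2=O)[C@H](/C=C(/C)C(O)CCC(=C)CO[Si](C)(C)C(C)(C)C)O1 | intermediate
20 | (4R,5S)-5-[(1Z)-6-({[tert-butyl(dimethyl)silyl]oxy}methyl)-3-hydroxy-2-methylhepta-1,6-dien-1-yl]-4-(hydroxymethyl)oxolan-2-one | OC[C@H]1CC(=O)O[C@H]1/C=C(/C)C(O)CCC(=C)CO[Si](C)(C)C(C)(C)C | intermediate
21 | (2S,3S)-2-[(1Z)-6-({[tert-butyl(dimethyl)silyl]oxy}methyl)-2-methyl-3-oxohepta-1,6-dien-1-yl]-5-oxooxolane-3-carbaldehyde | O=C[C@H]1CC(=O)O[C@H]1/C=C(/C)C(=O)CCC(=C)CO[Si](C)(C)C(C)(C)C | intermediate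
22 | (4R,5S)-5-[(1Z)-6-({[tert-butyl(dimethyl)silyl]oxy}methyl)-2-methyl-3-oxohepta-1,6-dien-1-yl]-4-[(E)-(hydroxyimino)methyl]oxolan-2-one | O/N=C/[C@H]1CC(=O)O[C@H]1/C=C(/C)C(=O)CCC(=C)CO[Si](C)(C)C(C)(C)C | intermediate
23 | C8 hydroximoyl chloride of 22 | ON=C(Cl)[C@H]1CC(=O)O[C@H]1/C=C(/C)C(=O)CCC(=C)CO[Si](C)(C)C(C)(C)C | intermediate
24 | C8 nitrile oxide of 22 | [O-][N+]#C[C@H]1CC(=O)O[C@H]1/C=C(/C)C(=O)CCC(=C)CO[Si](C)(C)C(C)(C)C | intermediate
25 | isoxazoline-bridged ten-membered (Z)-enone lactone (6S,7R,10R), C8=N–O–C10 bridge, C14–OTBS | C1C(=O)O[C@H]2/C=C(/C)C(=O)CC[C@]3(CO[Si](C)(C)C(C)(C)C)CC(=NO3)[C@@H]12 | intermediate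
26 | 10-hydroxy-8-imino-3-oxo macrocyclic lactone | C1C(=O)O[C@H]2/C=C(/C)C(=O)CC[C@](O)(CO[Si](C)(C)C(C)(C)C)CC(=N)[C@@H]12 | intermediate
27 | 10-hydroxy-3,8-dioxo macrocyclic lactone | C1C(=O)O[C@H]2/C=C(/C)C(=O)CC[C@](O)(CO[Si](C)(C)C(C)(C)C)CC(=O)[C@@H]12 | intermediate
28 | hemiketal ketone (3S,6S,7S,10R): 3-hydroxy-3,10-epoxy-8-oxo lactone, C14–OTBS | C1C(=O)O[C@H]2/C=C(/C)[C@]3(O)CC[C@](CO[Si](C)(C)C(C)(C)C)(CC(=O)[C@@H]12)O3 | intermediate
29 | (3S,6S,7R,8R,10R)-3,8-dihydroxy-3,10-epoxy lactone, C14–OTBS | C1C(=O)O[C@H]2/C=C(/C)[C@]3(O)CC[C@](CO[Si](C)(C)C(C)(C)C)(C[C@@H](O)[C@@H]12)O3 | intermediate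
30 | 3,8-bis(triethylsilyl) ether of 29 | C1C(=O)O[C@H]2/C=C(/C)[C@]3(O[Si](CC)(CC)CC)CC[C@](CO[Si](C)(C)C(C)(C)C)(C[C@@H](O[Si](CC)(CC)CC)[C@@H]12)O3 | intermediate
31 | lithium enolate of lactone 30 | C1=C(O[Li])O[C@H]2/C=C(/C)[C@]3(O[Si](CC)(CC)CC)CC[C@](CO[Si](C)(C)C(C)(C)C)(C[C@@H](O[Si](CC)(CC)CC)[C@@H]12)O3 | intermediate
32 | C11 (dimethylamino)methyl lactone (Mannich base, C11 undefined) | CN(C)CC1C(=O)O[C@H]2/C=C(/C)[C@]3(O[Si](CC)(CC)CC)CC[C@](CO[Si](C)(C)C(C)(C)C)(C[C@@H](O[Si](CC)(CC)CC)[C@@H]12)O3 | intermediate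
33 | C11 (trimethylammonio)methyl lactone iodide | C[N+](C)(C)CC1C(=O)O[C@H]2/C=C(/C)[C@]3(O[Si](CC)(CC)CC)CC[C@](CO[Si](C)(C)C(C)(C)C)(C[C@@H](O[Si](CC)(CC)CC)[C@@H]12)O3.[I-] | intermediate
34 | α-methylidene lactone, 3,8-bis(triethylsilyl) ether, C14–OTBS | C=C1C(=O)O[C@H]2/C=C(/C)[C@]3(O[Si](CC)(CC)CC)CC[C@](CO[Si](C)(C)C(C)(C)C)(C[C@@H](O[Si](CC)(CC)CC)[C@@H]12)O3 | intermediate
35 | α-methylidene lactone 3,8-diol, C14–OTBS | C=C1C(=O)O[C@H]2/C=C(/C)[C@]3(O)CC[C@](CO[Si](C)(C)C(C)(C)C)(C[C@@H](O)[C@@H]12)O3 | intermediate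
36 | (R)-2-methylbutanoic acid | CC[C@@H](C)C(=O)O | starting material
37 | O-acylisourea of 36 with dicyclohexylcarbodiimide | CC[C@@H](C)C(=O)OC(=NC1CCCCC1)NC1CCCCC1 | intermediate
38 | 8-O-[(2R)-2-methylbutanoyl] ester, C14–OTBS | C=C1C(=O)O[C@H]2/C=C(/C)[C@]3(O)CC[C@](CO[Si](C)(C)C(C)(C)C)(C[C@@H](OC(=O)[C@H](C)CC)[C@@H]12)O3 | intermediate
39 | CNP0328225.2 | C=C1C(=O)O[C@H]2/C=C(/C)[C@]3(O)CC[C@](CO)(C[C@@H](OC(=O)[C@H](C)CC)[C@@H]12)O3 | target

**Step count and risks**
Total steps: 21. Longest linear sequence: 20 (steps 1–7 and 9–21); step 8 is a one-step side branch.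

Steps most likely to fail:

1. Step 14. The ten-membered closure may be slower than dimerisation of the nitrile oxide to the furoxan, or the dipole may add to the other face of C9=C10 and give the 10-epimer. Fallback: postpone the C3 oxidation until after ring closure, so that the tether carries an sp3 carbinol and folds differently. Setting out from 20, primary-selective oxidation with catalytic 2,2,6,6-tetramethylpiperidin-1-oxyl and PhI(OAc)2 gives the C3-hydroxy aldehyde F1. Oximation with NH2OH·HCl/NaOAc gives the C3-hydroxy oxime F2. NaOCl at high dilution closes the isoxazoline-bridged allylic alcohol F3, either C3 epimer being usable. Dess–Martin oxidation of F3 returns to the route at 25.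

2. Step 16. The intrinsic facial bias of the bridged bicycle may override the catalyst, so that hydride reaches the wrong face of C8. Fallback: accept substrate control and invert afterwards. Setting out from 28, NaBH4/CeCl3 in MeOH at −78 °C gives the (8S) alcohol F4. A Mitsunobu reaction (PPh3, diisopropyl azodicarboxylate, ClCH2CO2H) converts it with inversion into the (8R) chloroacetate F5. Thiourea with NaHCO3 in EtOH removes the chloroacetyl group under near-neutral conditions and returns to the route at 29.

3. Step 9. The Et3N/TMSCl medium may isomerise the (Z)-enal through its silyl dienol ether, or the hindered β,β-disubstituted enal may add too slowly to the catalytic magnesium enolate, with loss of geometry and of anti selectivity. Fallback: use a preformed boron enolate that never exposes the enal to amine and silyl chloride. Setting out from 16 and 12, 16 is enolised with Bu2BOTf/i-Pr2NEt in CH2Cl2 at −78 °C and treated with 12 precomplexed with Et2AlCl. The chelated boron enolate reacts through an open transition state on the face away from the benzyl group and gives the same anti adduct as the free C6 alcohol with the C3 triethylsilyl ether retained, F6. Under the conditions of step 10 it returns to the route at 19.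

**Further compounds**
F1 | step 14 | (2S,3S)-2-[(1Z)-6-({[tert-butyl(dimethyl)silyl]oxy}methyl)-3-hydroxy-2-methylhepta-1,6-dien-1-yl]-5-oxooxolane-3-carbaldehyde | O=C[C@H]1CC(=O)O[C@H]1/C=C(/C)C(O)CCC(=C)CO[Si](C)(C)C(C)(C)C
F2 | step 14 | C3-hydroxy analogue of oxime 22 | O/N=C/[C@H]1CC(=O)O[C@H]1/C=C(/C)C(O)CCC(=C)CO[Si](C)(C)C(C)(C)C
F3 | step 14 | isoxazoline-bridged ten-membered lactone with C3 hydroxyl in place of the ketone | C1C(=O)O[C@H]2/C=C(/C)C(O)CC[C@]3(CO[Si](C)(C)C(C)(C)C)CC(=NO3)[C@@H]12
F4 | step 16 | (8S) epimer of alcohol 29 | C1C(=O)O[C@H]2/C=C(/C)[C@]3(O)CC[C@](CO[Si](C)(C)C(C)(C)C)(C[C@H](O)[C@@H]12)O3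
F5 | step 16 | (8R) chloroacetate of 29 | C1C(=O)O[C@H]2/C=C(/C)[C@]3(O)CC[C@](CO[Si](C)(C)C(C)(C)C)(C[C@@H](OC(=O)CCl)[C@@H]12)O3
F6 | step 9 | anti-aldol adduct with free C6 hydroxyl and C3 triethylsilyl ether | COC(=O)C[C@H](C(=O)N1[C@H](Cc2ccccc2)COC1=O)[C@@H](O)/C=C(/C)C(O[Si](CC)(CC)CC)CCC(=C)CO[Si](C)(C)C(C)(C)C
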